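Numbering follows the phakellins: pyrrole N1, C6 (aminal CH), N7 (methyl), C8, N9, C10 (spiro aminal carbon), C11–C13, N14, C15 (lactam C=O); ring A pyrrole, ring B ketopiperazine, ring C pyrrolidine, ring D cyclic guanidine.
Retrosynthetic cuts, in order: C8–NH2 (guanidine back to a urea); N1–C6 (ring B, from a C6 carbonyl via an N-acyliminium ion); C10–C11 together with N14–C13 (ring C, an acrolein unit); then the N14–C15 amide and the C10–N14 bond (azide on a 5-bromohydantoin).
Forward: ring D is present from the start as 3-methylhydantoin; C10 is aminated and acylated with the dibromopyrrole acid (ring A); ring C is annulated; ring B closes through N1 after reduction of the C6 carbonyl; the urea becomes the guanidine last.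
Enabling feature: C10 bears N9, N14 and C6 and is tied to ring C only by C10–C11 and by N14–C13. While C6 is still a hydantoin carbonyl, C10 is an acidic C–H next to an amide N–H, so the pair C10/N14 acts as a 1,2-C,N-dinucleophile towards a three-carbon enal.
Stereochemistry: C10 (R in the target) is set by the chiral squaramide base in the annulation; C6 (S) follows from C10 because ring B can only close cis across the C6–C10 bond of ring D.

Key step: step 6

Assumption: the quinine-derived squaramide is taken to deliver the (5S)-configured annulation product; if it favours the mirror image, the quinidine-derived pseudoenantiomer is used with no other change.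

Step 1
Reactants: 1 3-methylhydantoin (3-methylimidazolidine-2,4-dione)
Product: 2 tert-butyl 3-methyl-2,4-dioxoimidazolidine-1-carboxylate
Conditions: Boc2O (1.2 equiv), 4-(dimethylamino)pyridine (10 mol %), MeCN, rt
Reagents that add atoms: di-tert-butyl dicarbonate, CC(C)(C)OC(=O)OC(=O)OC(C)(C)C
Why: Nucleophile-catalysed N-acylation (Boc protection) of the only N–H, the ureide N1, which blocks this nitrogen and acidifies C5–H for the later steps.

Step 2
Reactants: 2 tert-butyl 3-methyl-2,4-dioxoimidazolidine-1-carboxylate
Product: 3 tert-butyl 5-bromo-3-methyl-2,4-dioxoimidazolidine-1-carboxylate (racemic)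
Conditions: NBS (1.05 equiv), visible light, PhCF3, rt
Reagents that add atoms: N-bromosuccinimide, O=C1CCC(=O)N1Br
Why: Wohl–Ziegler radical bromination at the captodative C5–H between the carbamate nitrogen and the C4 carbonyl, the same reactivity by which N-Boc glycine derivatives are photobrominated to α-bromoglycinates.

Step 3
Reactants: 3 tert-butyl 5-bromo-3-methyl-2,4-dioxoimidazolidine-1-carboxylate
Product: 4 tert-butyl 5-azido-3-methyl-2,4-dioxoimidazolidine-1-carboxylate (racemic)
Conditions: NaN3 (1.2 equiv), DMF, 0 °C; kept in solution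
Reagents that add atoms: sodium azide, [Na+].[N-]=[N+]=[N-]
Why: SN2 displacement of the highly activated α-bromo aminal by the non-basic azide ion, the standard entry to α-azidoglycine derivatives, which leaves C5–H and the carbamate untouched.

Step 4
Reactants: 4 tert-butyl 5-azido-3-methyl-2,4-dioxoimidazolidine-1-carboxylate
Product: 5 tert-butyl 5-amino-3-methyl-2,4-dioxoimidazolidine-1-carboxylate (racemic)
Conditions: H2 (1 atm), 10% Pd/C, EtOAc, rt; filtered and used at once
Reagents that add atoms: none
Why: Catalytic hydrogenation of the azide to the primary amine under neutral conditions that spare the Boc group, carried out before any aryl bromide is present.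

Step 5
Reactants: 5 tert-butyl 5-amino-3-methyl-2,4-dioxoimidazolidine-1-carboxylate; 6 4,5-dibromo-1H-pyrrole-2-carboxylic acid
Product: 7 tert-butyl 5-(4,5-dibromo-1H-pyrrole-2-carboxamido)-3-methyl-2,4-dioxoimidazolidine-1-carboxylate (racemic, C5 labile)
Conditions: N,N'-diisopropylcarbodiimide (1.1 equiv), 1-hydroxy-7-azabenzotriazole (1.1 equiv), DMF/CH2Cl2, 0 °C → rt
Reagents that add atoms: none
Why: Carbodiimide/active-ester amide coupling in which the primary amine is the only competent nucleophile, since the pyrrole N–H is not acylated without base, as in the usual unprotected couplings of this acid.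

Step 6
Reactants: 7 tert-butyl 5-(4,5-dibromo-1H-pyrrole-2-carboxamido)-3-methyl-2,4-dioxoimidazolidine-1-carboxylate; 8 acrolein
Product: 10 tert-butyl (5S)-6-(4,5-dibromo-1H-pyrrole-2-carbonyl)-7-hydroxy-3-methyl-2,4-dioxo-1,3,6-triazaspiro[4.4]nonane-1-carboxylate (both C7 epimers), via Michael adduct aldehyde 9 (not isolated)
Conditions: 8 (2 equiv, freshly distilled), quinine-derived squaramide 3-{[3,5-bis(trifluoromethyl)phenyl]amino}-4-{[(8α,9S)-6′-methoxycinchonan-9-yl]amino}cyclobut-3-ene-1,2-dione (10 mol %), CH2Cl2, −40 → −20 °C
Reagents that add atoms: none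
Why: The quinuclidine nitrogen of the catalyst removes the C5–H of 7, which is flanked by the C4 carbonyl, the Boc-acylated N1 and the acylamino nitrogen, and the planar enolate, held by the squaramide N–H bonds, adds through C5 to acrolein activated by the protonated amine; the closest known reaction types are squaramide-base Michael additions of 5-substituted hydantoin-type pronucleophiles and cinchona-base additions of tertiary C–H acids to acrolein. The aldehyde 9 is then trapped by the amide N–H in a 5-exo-trig hemiaminal closure, as in Michael–hemiaminal annulations of α-amido C–H acids with enals, which closes ring C and forms C10–C11 and N14–C13 in one operation. The only lasting stereocentre, the spiro carbon C5 (C10 of the target), is set by catalyst control: the chiral ion pair exposes one face of the enolate to the acceptor, acrolein has no β-substituent to control, and the hemiaminal epimers are removed in step 7. The step needs C- rather than N-alkylation and closure through the amide nitrogen only: Boc on N1 removes the competing ring N–H and raises the C5–H acidity, and any aza-Michael adduct at the pyrrole nitrogen is reversible under the same base, whereas C-alkylation is locked by the hemiaminal closure. The racemic, labile C5 of 7 is no drawback because deprotonation erases it.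

Step 7
Reactants: 10 tert-butyl (5S)-6-(4,5-dibromo-1H-pyrrole-2-carbonyl)-7-hydroxy-3-methyl-2,4-dioxo-1,3,6-triazaspiro[4.4]nonane-1-carboxylate
Product: 12 (5R)-6-(4,5-dibromo-1H-pyrrole-2-carbonyl)-3-methyl-1,3,6-triazaspiro[4.4]nonane-2,4-dione, via Boc-protected spiro pyrrolidine 11 (not isolated)
Conditions: Et3SiH (4 equiv), CF3CO2H (5 equiv), CH2Cl2, −20 → 0 °C; then CF3CO2H/CH2Cl2 1:2, rt
Reagents that add atoms: none
Why: Ionic hydrogenation, in which the acid ionizes the N-acyl hemiaminal to an N-acyliminium ion that the silane reduces irreversibly (draining any reversible trapping by neighbouring nucleophiles) before stronger acid cleaves the Boc carbamate; both C7 epimers converge, the quaternary centre is untouched, and its descriptor changes from S to R only because the priorities of N1 and N6 swap when Boc is lost.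

Step 8
Reactants: 12 (5R)-6-(4,5-dibromo-1H-pyrrole-2-carbonyl)-3-methyl-1,3,6-triazaspiro[4.4]nonane-2,4-dione
Product: 13 (5R)-6-(4,5-dibromo-1H-pyrrole-2-carbonyl)-4-hydroxy-3-methyl-1,3,6-triazaspiro[4.4]nonan-2-one (both C4 epimers)
Conditions: NaBH4 (3 equiv), MeOH/THF 1:1, −10 → 0 °C
Reagents that add atoms: none
Why: Partial hydride reduction of an imide to a hydroxy aminal, selective for C4 because C2 is a urea and the pyrrole carboxamide is deactivated further once the pyrrole N–H is deprotonated; with N1–H free the N3 ureide is too poor a leaving group for ring opening, so reduction should stop at the carbinol, whose configuration is immaterial.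

Step 9
Reactants: 13 (5R)-6-(4,5-dibromo-1H-pyrrole-2-carbonyl)-4-hydroxy-3-methyl-1,3,6-triazaspiro[4.4]nonan-2-one
Product: 14 (6S,10R)-7-N-methyldibromophakellstatin (the tetracyclic urea: rings A–D of the target with C8=O and N9–H)
Conditions: CF3CO2H (10 equiv), CH2Cl2, 0 °C → rt
Reagents that add atoms: none
Why: N-acyliminium cyclization (intramolecular amidoalkylation) in which acid ionizes the carbinol to an N-carbamoyl iminium ion that has no α-hydrogen to lose and is captured by the pyrrole nitrogen in a 6-exo-trig closure of ring B, nitrogen being the kinetic site over the acyl- and bromine-deactivated pyrrole C4; the new C6 centre can only form cis to N14 on C10, since a trans fusion of rings B and D is prohibitively strained.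

Step 10
Reactants: 14 (6S,10R)-7-N-methyldibromophakellstatin
Product: 16 (−)-7-N-methyldibromophakellin, via O-ethylisouronium tetrafluoroborate 15 (not isolated)
Conditions: Et3OBF4 (1.5 equiv), CH2Cl2, rt; then NH3 (7 M in MeOH), sealed tube, 60 °C; aq Na2CO3
Reagents that add atoms: ammonia, N
Why: Urea-to-guanidine exchange through an isourea, in which the urea oxygen, the most nucleophilic oxygen present, is ethylated by the trialkyloxonium salt and ammonia then replaces ethanol by addition–elimination at C8, leaving both aminal centres untouched.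

Compound list
1 | 3-methylhydantoin (3-methylimidazolidine-2,4-dione) | CN1C(=O)CNC1=O | starting material
2 | tert-butyl 3-methyl-2,4-dioxoimidazolidine-1-carboxylate | CN1C(=O)CN(C(=O)OC(C)(C)C)C1=O | intermediate
3 | tert-butyl 5-bromo-3-methyl-2,4-dioxoimidazolidine-1-carboxylate (racemic) | CN1C(=O)C(Br)N(C(=O)OC(C)(C)C)C1=O | intermediate
4 | tert-butyl 5-azido-3-methyl-2,4-dioxoimidazolidine-1-carboxylate (racemic) | CN1C(=O)C(N=[N+]=[N-])N(C(=O)OC(C)(C)C)C1=O | intermediate
5 | tert-butyl 5-amino-3-methyl-2,4-dioxoimidazolidine-1-carboxylate (racemic) | CN1C(=O)C(N)N(C(=O)OC(C)(C)C)C1=O | intermediate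
6 | 4,5-dibromo-1H-pyrrole-2-carboxylic acid | OC(=O)c1cc(Br)c(Br)[nH]1 | starting material
7 | tert-butyl 5-(4,5-dibromo-1H-pyrrole-2-carboxamido)-3-methyl-2,4-dioxoimidazolidine-1-carboxylate (racemic) | CN1C(=O)N(C(=O)OC(C)(C)C)C(NC(=O)c2cc(Br)c(Br)[nH]2)C1=O | intermediate
8 | acrolein (prop-2-enal) | C=CC=O | starting material
9 | tert-butyl (5S)-5-(4,5-dibromo-1H-pyrrole-2-carboxamido)-3-methyl-2,4-dioxo-5-(3-oxopropyl)imidazolidine-1-carboxylate | CN1C(=O)N(C(=O)OC(C)(C)C)[C@](CCC=O)(NC(=O)c2cc(Br)c(Br)[nH]2)C1=O | intermediate
10 | tert-butyl (5S)-6-(4,5-dibromo-1H-pyrrole-2-carbonyl)-7-hydroxy-3-methyl-2,4-dioxo-1,3,6-triazaspiro[4.4]nonane-1-carboxylate (both C7 epimers) | CN1C(=O)N(C(=O)OC(C)(C)C)[C@]2(N(C(=O)c3cc(Br)c(Br)[nH]3)C(O)CC2)C1=O | intermediate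
11 | tert-butyl (5S)-6-(4,5-dibromo-1H-pyrrole-2-carbonyl)-3-methyl-2,4-dioxo-1,3,6-triazaspiro[4.4]nonane-1-carboxylate | CN1C(=O)N(C(=O)OC(C)(C)C)[C@]2(N(C(=O)c3cc(Br)c(Br)[nH]3)CCC2)C1=O | intermediate
12 | (5R)-6-(4,5-dibromo-1H-pyrrole-2-carbonyl)-3-methyl-1,3,6-triazaspiro[4.4]nonane-2,4-dione | CN1C(=O)N[C@]2(N(C(=O)c3cc(Br)c(Br)[nH]3)CCC2)C1=O | intermediate
13 | (5R)-6-(4,5-dibromo-1H-pyrrole-2-carbonyl)-4-hydroxy-3-methyl-1,3,6-triazaspiro[4.4]nonan-2-one (both C4 epimers) | CN1C(=O)N[C@]2(N(C(=O)c3cc(Br)c(Br)[nH]3)CCC2)C1O | intermediate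
14 | (6S,10R)-7-N-methyldibromophakellstatin (tetracyclic urea) | CN1C(=O)N[C@]23CCCN2C(=O)c2cc(Br)c(Br)n2[C@H]13 | intermediate
15 | (6S,10S)-8-O-ethylisouronium tetrafluoroborate of 14 | CN1C(OCC)=[NH+][C@]23CCCN2C(=O)c2cc(Br)c(Br)n2[C@H]13.F[B-](F)(F)F | intermediate
16 | (−)-7-N-methyldibromophakellin, (6S,10R) | CN1C(N)=N[C@]23CCCN2C(=O)c2cc(Br)c(Br)n2[C@H]13 | target

Total step count: 10.
Longest linear sequence: 10 steps (1 → 16); 6 and 8 are commercial and enter directly.

Steps most likely to fail

Step 6. Facial discrimination at the planar hydantoin enolate may be insufficient, and reversible aza-Michael alkylation at the acidic pyrrole nitrogen may erode conversion and selectivity. The fallback gives up asymmetric catalysis for a racemic annulation with separation of enantiomers; it sets out from 7 and 8 and returns at 12. With an achiral base (DABCO, CH2Cl2, 0 °C) the annulation should give 10 in admixture with the (5R)-hemiaminal F2, formed by way of 9 and the (5R)-aldehyde F1. Under the conditions of step 7 this mixture is deoxygenated to 11 and the (5R)-Boc spiro pyrrolidine F3 and then stripped of Boc to give 12 and the (5S)-hydantoin F4. These two differ only at the one quaternary centre and are separated by preparative chromatography on a chiral stationary phase; 12 re-enters at step 8.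

Step 9. Under acid the neutral pyrrole may close through C4 instead of N1, or the new aminal may re-ionize and drift to the C-linked isomer. The fallback replaces acid-promoted capture by base-promoted N-alkylation of the pyrrolide; it sets out from 13 and returns at 14. SOCl2 (CH2Cl2, 0 °C) exchanges the hemiaminal hydroxyl for chloride to give the (5R)-4-chloroimidazolidinone F5. K2CO3 in MeCN then deprotonates the pyrrole, and the anion, whose charge sits on nitrogen, alkylates at N1 as azole anions do with N-(α-chloroalkyl) amides, closing ring B to 14.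

Step 10. Displacement of ethoxide from the hindered isouronium ion by ammonia may be slow, with hydrolysis back to the urea on work-up. The fallback uses a stronger, non-volatile amine as an ammonia surrogate followed by acidolytic unmasking; it sets out from 15 and returns at 16. 2,4-Dimethoxybenzylamine (CH2Cl2/MeOH, 40 °C) replaces the ethoxy group to give the N-(2,4-dimethoxybenzyl)guanidine F6. CF3CO2H with Et3SiH at 50 °C then cleaves the electron-rich benzyl group, the silane reducing the benzyl cation, to give 16.

Further compounds
F1 | step 6 | tert-butyl (5R)-5-(4,5-dibromo-1H-pyrrole-2-carboxamido)-3-methyl-2,4-dioxo-5-(3-oxopropyl)imidazolidine-1-carboxylate | CN1C(=O)N(C(=O)OC(C)(C)C)[C@@](CCC=O)(NC(=O)c2cc(Br)c(Br)[nH]2)C1=O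
F2 | step 6 | tert-butyl (5R)-6-(4,5-dibromo-1H-pyrrole-2-carbonyl)-7-hydroxy-3-methyl-2,4-dioxo-1,3,6-triazaspiro[4.4]nonane-1-carboxylate (both C7 epimers) | CN1C(=O)N(C(=O)OC(C)(C)C)[C@@]2(N(C(=O)c3cc(Br)c(Br)[nH]3)C(O)CC2)C1=O
F3 | step 6 | tert-butyl (5R)-6-(4,5-dibromo-1H-pyrrole-2-carbonyl)-3-methyl-2,4-dioxo-1,3,6-triazaspiro[4.4]nonane-1-carboxylate | CN1C(=O)N(C(=O)OC(C)(C)C)[C@@]2(N(C(=O)c3cc(Br)c(Br)[nH]3)CCC2)C1=O
F4 | step 6 | (5S)-6-(4,5-dibromo-1H-pyrrole-2-carbonyl)-3-methyl-1,3,6-triazaspiro[4.4]nonane-2,4-dione | CN1C(=O)N[C@@]2(N(C(=O)c3cc(Br)c(Br)[nH]3)CCC2)C1=O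
F5 | step 9 | (5R)-4-chloro-6-(4,5-dibromo-1H-pyrrole-2-carbonyl)-3-methyl-1,3,6-triazaspiro[4.4]nonan-2-one (both C4 epimers) | CN1C(=O)N[C@]2(N(C(=O)c3cc(Br)c(Br)[nH]3)CCC2)C1Cl
F6 | step 10 | (6S,10R)-N-(2,4-dimethoxybenzyl)-7-N-methyldibromophakellin | CN1C(NCc4ccc(OC)cc4OC)=N[C@]23CCCN2C(=O)c2cc(Br)c(Br)n2[C@H]13
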